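The earlier runs and the new flask stem from a simulated flask for an exercise.

I started from the leftover, the fraction of the solid substrate still lying in the flask, and not from the target made.

- midnight: solid substrate 0.68 M; gas phase 46 mM (held); the very flask that is asked about, followed so far
- flask: solid substrate 0.68 M; gas phase 46 mM (held); time 8.0 h

midnight run (percent of the solid substrate charged)

| time / h | target / % | solid substrate / % |
|---|---|---|
| 0.200 | 1.6 | 97.9 |
| 0.333 | 3.7 | 96.5 |
| 0.667 | 6.4 | 93.9 |
| 1.33 | 12.5 | 87.7 |
| 2.50 | 23.8 | 76.9 |

(readings scatter by 0.5 percentage points)

- solid substrate is a solid; its amount is given per volume of the solution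
- the numbers in the tables scatter with a standard deviation of 0.5 percentage points
- at the start none of the gas phase is in solution
- at the start none of the solid substrate is in solution

- target at 8.0 h, in percent of the solid substrate charged
- concentration of dissolved gas in solution at 8.0 h, in percent of saturation

The flask asked about is the midnight run itself, so I turned the question round: what would the midnight run have had to show for its solid to reach nothing by 8.0 h? On a straight fall, the fraction left at 2.50 h would have been 68.8 %. The reading was 76.9 %, higher than that by 8.1 percentage points, against a scatter of 0.5 points.

So I carried the emptying time, the hours a straight, zero-order fall of the solid fraction takes to reach nothing: 10.8 h. It held earlier, too. At 1.33 h it gave 87.7 % left, and 87.7 % was read. For 8.0 h it gave 26.1 % left. Target and solid summed to about the whole charge in the midnight run, so I expected 73.9 % of target. For the dissolved gas I reckoned nothing.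

The forecast gave 76 % of target and 85 % of saturation, holding that “the rate is zero order until the solid runs out”. My target was lower than the forecast's by 2.1 points.

The flask gave 73.1 % of target, with 24.9 % of solid substrate left. Its dissolved gas stood at 99.9 % of saturation, higher than the forecast by 15 points.

    starting material + dissolved gas → target (k = 0.500 /M/s)
    gas phase ⇌ dissolved gas, rate k2*(csat - [dissolved gas]) (kL = 0.325 /s)
    starting material → decomposition product (k = 2.10 × 10⁻⁷ /s)
    starting material + target → side product (k = 0.00112 /M/s)
    solid substrate ⇌ starting material, rate k5*(cs5 - [starting material]) while solid is left; crystals form when [starting material] > cs5 (solubility = 37.0 mM, k = 4.89 × 10⁻⁴ /s)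

The neighbouring flask had the same charges and was read at 3.0 h. The emptying time put its fraction left at 72.2 %. That neighbouring flask gave 27.8 % of target and held 72 % of the charge, solid or dissolved.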